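The plan hinges on breaking the O1–C2 bond of the oxolane (O1; C2 with ring B; C3; C4; C5 with ring C). Because C2 is a benzylic ether carbon activated by the para oxygen of ring B, and the target places ring B anti to the methyl on C3 (the lower-energy arrangement), this centre can be created last under equilibrating acid. A 1,4-diaryl-2,3-dimethylbutane-1,4-diol with C3, C4 and C5 already fixed and both C2 carbinol epimers is ionised at C2; the C5 hydroxyl traps the cation, closing the ring and setting C2 at once. Ring C carries a tosylate so that C5 stays put. The threo side chain is attached afterwards.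

Key step: step 9

Assumption: the oxolane is numbered O1, C2 (ring B), C3, C4, C5 (ring C), and ring A is the side-chain aryl group with C7 the carbinol and C8 the ether carbon; on this numbering the target is (2R,3R,4R,5S) in the ring (2,3-trans, 3,4-trans, 4,5-cis) and (7R,8R), i.e. threo, in the side chain (Ts = 4-methylphenylsulfonyl, Bn = benzyl, Ipc = isopinocampheyl from (+)-α-pinene).

Step 1
Reactants: 1 vanillin
Product: 2 4-formyl-2-methoxyphenyl 4-methylbenzenesulfonate
Conditions: TsCl, Et3N, DMAP (cat.), CH2Cl2, 0 °C → rt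
Reagents that add atoms: 4-methylbenzenesulfonyl chloride, Cc1ccc(cc1)S(Cl)(=O)=O
Why: O-Sulfonylation of the phenol under amine base is routine and should give the aryl tosylate, which protects ring C and makes it electron-poor for the later ring closure.

Step 2
Reactants: 2 vanillin tosylate; 3 (Z)-but-2-ene
Product: 7 4-[(1S,2R)-1-hydroxy-2-methylbut-3-enyl]-2-methoxyphenyl 4-methylbenzenesulfonate, via (Z)-crotylpotassium 4 (not isolated), via (Z)-crotyldiisopinocampheylborane 5 (not isolated), via diisopinocampheylborinate ester 6 (not isolated)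
Conditions: 3, KOt-Bu, n-BuLi, THF, −78 → −45 °C; (−)-Ipc2BOMe, −78 °C; BF3·OEt2; then 2, −78 °C; NaBO3·4H2O, THF/H2O, rt
Reagents that add atoms: none
Why: Brown asymmetric (Z)-crotylboration through a closed chair (Zimmerman–Traxler) transition state should give the syn alcohol, the Z geometry setting the 1,2-syn relationship and the (+)-α-pinene-derived Ipc groups directing attack to the Si face of the aldehyde, so that C1 (S, the future C5) and C2 (R, the future C4) are both set here.

Step 3
Reactants: 7 syn homoallylic alcohol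
Product: 9 4-[(1S,2R)-1,4-dihydroxy-2-methylbutyl]-2-methoxyphenyl 4-methylbenzenesulfonate, via bis(9-BBN) adduct 8 (not isolated)
Conditions: 9-BBN (2.5 equiv), THF, 0 °C → rt; NaBO3·4H2O, H2O, rt
Reagents that add atoms: sodium perborate tetrahydrate, [Na+].[O-]OB=O.O.O.O.O
Why: Anti-Markovnikov hydroboration–oxidation with 9-BBN should place the hydroxyl on the terminal carbon only, the free alcohol merely consuming one equivalent of borane, and the mild perborate oxidation should leave the aryl tosylate and both stereocentres untouched.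

Step 4
Reactants: 9 1,4-diol
Product: 11 (4R,5S)-5-(3-methoxy-4-tosyloxyphenyl)-4-methyloxolan-2-one (4,5-cis), via lactol 10 (not isolated)
Conditions: TEMPO (0.2 equiv), PhI(OAc)2 (2.5 equiv), CH2Cl2, rt
Reagents that add atoms: none
Why: TEMPO/PhI(OAc)2 oxidative lactonisation should oxidise the primary alcohol selectively, the aldehyde being trapped by the benzylic hydroxyl as a lactol that is oxidised on to the γ-lactone without touching C4 or C5.

Step 5
Reactants: 11 cis lactone
Product: 13 (3R,4R,5S)-5-(3-methoxy-4-tosyloxyphenyl)-3,4-dimethyloxolan-2-one (3,4-trans and 4,5-cis), via lithium enolate 12 (not isolated)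
Conditions: LiHMDS (1.1 equiv), THF, −78 °C; MeI, −78 → −40 °C
Reagents that add atoms: iodomethane, CI
Why: Alkylation of the lactone lithium enolate with MeI should occur on the face opposite the C4 methyl and C5 aryl groups (both on one face), setting C3 (R) trans to the C4 methyl.

Step 6
Reactants: 14 4-bromo-2-methoxyphenol
Product: 15 1-(benzyloxy)-4-bromo-2-methoxybenzene
Conditions: BnBr, K2CO3, DMF, rt
Reagents that add atoms: benzyl bromide, BrCc1ccccc1
Why: Williamson etherification of the phenoxide with benzyl bromide is routine and gives the aryl bromide that serves for ring B here and for ring A in step 12.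

Step 7
Reactants: 13 trans-dimethyl lactone; 15 aryl bromide
Product: 19 (2R,3R,4S)-1-(4-benzyloxy-3-methoxyphenyl)-4-hydroxy-4-(3-methoxy-4-tosyloxyphenyl)-2,3-dimethylbutan-1-one, via aryllithium 16 (not isolated), via arylcerium dichloride 17 (not isolated), via cyclic hemiketal 18 (not isolated)
Conditions: 15, n-BuLi, THF, −78 °C; anhydrous CeCl3, −78 °C; then 13, −78 °C; aq. NH4Cl
Reagents that add atoms: none
Why: Bromine–lithium exchange and transmetallation give a weakly basic arylcerium reagent whose single nucleophilic acyl addition to the lactone stops at the metal hemiketalate at −78 °C, so that work-up should give the γ-hydroxy aryl ketone without double addition, enolisation at C3 or attack on the tosylate.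

Step 8
Reactants: 19 ketol
Product: 20 (1RS,2R,3R,4S)-1-(4-benzyloxy-3-methoxyphenyl)-4-(3-methoxy-4-tosyloxyphenyl)-2,3-dimethylbutane-1,4-diol
Conditions: NaBH4, MeOH/THF, 0 °C
Reagents that add atoms: none
Why: Borohydride reduction of the aryl ketone should give the 1,4-diol as both C2 carbinol epimers, which is acceptable because C2 is re-formed in step 9.

Step 9
Reactants: 20 1,4-diol (C2 epimers)
Product: 22 (2R,3R,4R,5S)-2-(4-benzyloxy-3-methoxyphenyl)-5-(3-methoxy-4-tosyloxyphenyl)-3,4-dimethyloxolane, via benzylic cation 21 (not isolated)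
Conditions: BF3·OEt2 (0.2 equiv), CH2Cl2, −40 → 0 °C; aq. NaHCO3
Reagents that add atoms: none
Why: BF3 activates the C2 hydroxyl of both carbinol epimers, and its departure leaves one common benzylic cation stabilised by the para benzyloxy group of ring B, which the C5 oxygen then traps. The closest known reaction is the acid-promoted cyclodehydration of 1,4-diaryl-butane-1,4-diols to 2,5-diaryl oxolanes, together with the acid-induced C2 epimerisation of 2-aryl oxolanes. The ring closes by a 5-exo-trig attack of oxygen on the trigonal cationic carbon, forming O1–C2. The new C2 centre is governed by the neighbouring C3 methyl: ring B should end up on the opposite face, and because closure is reversible under the acid the 2,3-trans arrangement is also the thermodynamic outcome. The step needs ionisation at C2 and not at C5, and no Friedel–Crafts attack on ring C; both are secured by the electron-poor tosylated ring C, which can neither stabilise a C5 cation nor act as a π-nucleophile, so C5 keeps its S configuration.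

Step 10
Reactants: 22 benzyl ether
Product: 23 4-[(2S,3R,4R,5R)-5-(4-hydroxy-3-methoxyphenyl)-3,4-dimethyloxolan-2-yl]-2-methoxyphenyl 4-methylbenzenesulfonate (ring B phenol; 2R,3R,4R,5S on the numbering used here)
Conditions: H2 (1 atm), 10% Pd/C, EtOAc, rt
Reagents that add atoms: none
Why: Palladium-catalysed hydrogenolysis of the aryl benzyl ether in neutral ethyl acetate should be much faster than cleavage of the ring benzylic C–O bonds and leaves the aryl tosylate untouched.

Step 11
Reactants: 24 ethyl (S)-lactate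
Product: 25 (S)-2-hydroxy-N-methoxy-N-methylpropanamide
Conditions: MeNHOMe·HCl, i-PrMgCl, THF, −20 → 0 °C
Reagents that add atoms: N,O-dimethylhydroxylamine hydrochloride, CNOC.Cl
Why: Direct aminolysis of the ester by the magnesium amide of N,O-dimethylhydroxylamine (Weinreb amide formation) should proceed with the hydroxyl carried as its magnesium alkoxide and without enolising the stereocentre.

Step 12
Reactants: 25 Weinreb amide; 15 aryl bromide
Product: 27 (S)-1-(4-benzyloxy-3-methoxyphenyl)-2-hydroxypropan-1-one, via arylmagnesium bromide 26 (not isolated)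
Conditions: 15, Mg, THF; 25, i-PrMgCl (1.0 equiv), THF, −20 °C; then the Grignard solution (1.5 equiv), 0 °C → rt; aq. NH4Cl
Reagents that add atoms: none
Why: Grignard addition to the Weinreb amide should stop at the chelated tetrahedral intermediate and give the aryl ketone on work-up, the adjacent magnesium alkoxide preventing enolisation so that the S configuration is kept.

Step 13
Reactants: 27 α-hydroxy ketone
Product: 28 (S)-1-(4-benzyloxy-3-methoxyphenyl)-1-oxopropan-2-yl 4-methylbenzenesulfonate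
Conditions: TsCl, pyridine, DMAP (cat.), CH2Cl2, 0 °C
Reagents that add atoms: 4-methylbenzenesulfonyl chloride, Cc1ccc(cc1)S(Cl)(=O)=O
Why: O-Sulfonylation of the secondary alcohol with retention gives the carbonyl-activated leaving group, and the weak base pyridine at 0 °C should not enolise the ketone.

Step 14
Reactants: 23 ring B phenol; 28 (S)-α-tosyloxy ketone
Product: 29 (2R)-1-(4-benzyloxy-3-methoxyphenyl)-2-{4-[(2R,3R,4R,5S)-5-(3-methoxy-4-tosyloxyphenyl)-3,4-dimethyloxolan-2-yl]-2-methoxyphenoxy}propan-1-one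
Conditions: K2CO3, 18-crown-6 (cat.), MeCN, rt
Reagents that add atoms: none
Why: SN2 displacement (Williamson etherification) of the carbonyl-activated secondary tosylate by the ring B phenoxide should proceed with inversion and so set C8 (R).

Step 15
Reactants: 29 α-aryloxy ketone
Product: 30 (1R,2R)-1-(4-benzyloxy-3-methoxyphenyl)-2-{4-[(2R,3R,4R,5S)-5-(3-methoxy-4-tosyloxyphenyl)-3,4-dimethyloxolan-2-yl]-2-methoxyphenoxy}propan-1-ol (threo)
Conditions: L-Selectride, THF, −78 °C; aq. NH4Cl
Reagents that add atoms: none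
Why: Felkin–Anh-controlled hydride reduction with a bulky, poorly chelating reagent: with the C8–OAr bond anti to the incoming hydride, attack past the C8 hydrogen should set C7 (R), i.e. the threo alcohol.

Step 16
Reactants: 30 threo alcohol
Product: 31 (1R,2R)-1-(4-benzyloxy-3-methoxyphenyl)-2-{4-[(2R,3R,4R,5S)-5-(4-hydroxy-3-methoxyphenyl)-3,4-dimethyloxolan-2-yl]-2-methoxyphenoxy}propan-1-ol
Conditions: KOH, MeOH/THF, 60 °C; then aq. NH4Cl
Reagents that add atoms: none
Why: Alkaline S–O cleavage of the aryl sulfonate (sulfonate ester hydrolysis) should free the ring C phenol, while the alkyl aryl ethers and the benzylic alcohol, whose ring A phenol is still benzylated and so cannot form a quinone methide, are stable to base.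

Step 17
Reactants: 31 ring A benzyl ether
Product: 32 (1R,2R)-1-(4-hydroxy-3-methoxyphenyl)-2-{4-[(2R,3R,4R,5S)-5-(4-hydroxy-3-methoxyphenyl)-3,4-dimethyloxolan-2-yl]-2-methoxyphenoxy}propan-1-ol (target)
Conditions: H2 (1 atm), 10% Pd/C, EtOAc, rt
Reagents that add atoms: none
Why: Hydrogenolysis of the remaining aryl benzyl ether under neutral conditions should give the target, O-benzyl cleavage being faster than hydrogenolysis of the benzylic alcohol or of the ring C–O bonds.

Compound list

1 | vanillin (4-hydroxy-3-methoxybenzaldehyde) | COc1cc(C=O)ccc1O | starting material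
2 | 4-formyl-2-methoxyphenyl 4-methylbenzenesulfonate (vanillin tosylate) | COc1cc(C=O)ccc1OS(=O)(=O)c1ccc(C)cc1 | intermediate
3 | (Z)-but-2-ene | C/C=C\C | starting material
4 | (Z)-crotylpotassium | [K+].[CH2-]/C=C\C | intermediate
5 | (Z)-but-2-enylbis[(1R,2S,3R,5R)-2,6,6-trimethylbicyclo[3.1.1]hept-3-yl]borane | C/C=C\CB([C@@H]1C[C@@H]2C[C@@H](C2(C)C)[C@H]1C)[C@@H]1C[C@@H]2C[C@@H](C2(C)C)[C@H]1C | intermediate
6 | (1S,2R)-1-(3-methoxy-4-tosyloxyphenyl)-2-methylbut-3-enyl diisopinocampheylborinate | B(O[C@H](c1ccc(OS(=O)(=O)c2ccc(C)cc2)c(OC)c1)[C@H](C)C=C)([C@@H]1C[C@@H]2C[C@@H](C2(C)C)[C@H]1C)[C@@H]1C[C@@H]2C[C@@H](C2(C)C)[C@H]1C | intermediate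
7 | 4-[(1S,2R)-1-hydroxy-2-methylbut-3-enyl]-2-methoxyphenyl 4-methylbenzenesulfonate (syn) | O[C@H](c1ccc(OS(=O)(=O)c2ccc(C)cc2)c(OC)c1)[C@H](C)C=C | intermediate
8 | bis(9-BBN) adduct of 7 (C4–B and O–B) | O([C@H](c1ccc(OS(=O)(=O)c2ccc(C)cc2)c(OC)c1)[C@H](C)CCB1C2CCCC1CCC2)B1C2CCCC1CCC2 | intermediate
9 | 4-[(1S,2R)-1,4-dihydroxy-2-methylbutyl]-2-methoxyphenyl 4-methylbenzenesulfonate | O[C@H](c1ccc(OS(=O)(=O)c2ccc(C)cc2)c(OC)c1)[C@H](C)CCO | intermediate
10 | (4R,5S)-5-(3-methoxy-4-tosyloxyphenyl)-4-methyloxolan-2-ol (lactol, both anomers) | OC1O[C@H](c2ccc(OS(=O)(=O)c3ccc(C)cc3)c(OC)c2)[C@H](C)C1 | intermediate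
11 | (4R,5S)-5-(3-methoxy-4-tosyloxyphenyl)-4-methyloxolan-2-one | O=C1O[C@H](c2ccc(OS(=O)(=O)c3ccc(C)cc3)c(OC)c2)[C@H](C)C1 | intermediate
12 | lithium enolate of 11 | [Li]OC1=C[C@@H](C)[C@@H](c2ccc(OS(=O)(=O)c3ccc(C)cc3)c(OC)c2)O1 | intermediate
13 | (3R,4R,5S)-5-(3-methoxy-4-tosyloxyphenyl)-3,4-dimethyloxolan-2-one | O=C1O[C@H](c2ccc(OS(=O)(=O)c3ccc(C)cc3)c(OC)c2)[C@H](C)[C@H]1C | intermediate
14 | 4-bromo-2-methoxyphenol | COc1cc(Br)ccc1O | starting material
15 | 1-(benzyloxy)-4-bromo-2-methoxybenzene | COc1cc(Br)ccc1OCc1ccccc1 | intermediate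
16 | (4-benzyloxy-3-methoxyphenyl)lithium | [Li]c1ccc(OCc2ccccc2)c(OC)c1 | intermediate
17 | (4-benzyloxy-3-methoxyphenyl)cerium dichloride | Cl[Ce](Cl)c1ccc(OCc2ccccc2)c(OC)c1 | intermediate
18 | (3R,4R,5S)-2-(4-benzyloxy-3-methoxyphenyl)-5-(3-methoxy-4-tosyloxyphenyl)-3,4-dimethyloxolan-2-ol (cyclic hemiketal, present as its metal alkoxide) | OC1(c2ccc(OCc3ccccc3)c(OC)c2)O[C@H](c2ccc(OS(=O)(=O)c3ccc(C)cc3)c(OC)c2)[C@H](C)[C@H]1C | intermediate
19 | (2R,3R,4S)-1-(4-benzyloxy-3-methoxyphenyl)-4-hydroxy-4-(3-methoxy-4-tosyloxyphenyl)-2,3-dimethylbutan-1-one | O[C@H](c1ccc(OS(=O)(=O)c2ccc(C)cc2)c(OC)c1)[C@H](C)[C@@H](C)C(=O)c1ccc(OCc2ccccc2)c(OC)c1 | intermediate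
20 | (1RS,2R,3R,4S)-1-(4-benzyloxy-3-methoxyphenyl)-4-(3-methoxy-4-tosyloxyphenyl)-2,3-dimethylbutane-1,4-diol (key-step precursor) | O[C@H](c1ccc(OS(=O)(=O)c2ccc(C)cc2)c(OC)c1)[C@H](C)[C@@H](C)C(O)c1ccc(OCc2ccccc2)c(OC)c1 | intermediate
21 | C2 benzylic cation from 20 | O[C@H](c1ccc(OS(=O)(=O)c2ccc(C)cc2)c(OC)c1)[C@H](C)[C@@H](C)[CH+]c1ccc(OCc2ccccc2)c(OC)c1 | intermediate
22 | (2R,3R,4R,5S)-2-(4-benzyloxy-3-methoxyphenyl)-5-(3-methoxy-4-tosyloxyphenyl)-3,4-dimethyloxolane (key-step product) | COc1cc([C@@H]2O[C@H](c3ccc(OS(=O)(=O)c4ccc(C)cc4)c(OC)c3)[C@H](C)[C@H]2C)ccc1OCc1ccccc1 | intermediate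
23 | (2R,3R,4R,5S)-2-(4-hydroxy-3-methoxyphenyl)-5-(3-methoxy-4-tosyloxyphenyl)-3,4-dimethyloxolane | COc1cc([C@@H]2O[C@H](c3ccc(OS(=O)(=O)c4ccc(C)cc4)c(OC)c3)[C@H](C)[C@H]2C)ccc1O | intermediate
24 | ethyl (S)-lactate | CCOC(=O)[C@H](C)O | starting material
25 | (S)-2-hydroxy-N-methoxy-N-methylpropanamide | C[C@H](O)C(=O)N(C)OC | intermediate
26 | (4-benzyloxy-3-methoxyphenyl)magnesium bromide | Br[Mg]c1ccc(OCc2ccccc2)c(OC)c1 | intermediate
27 | (S)-1-(4-benzyloxy-3-methoxyphenyl)-2-hydroxypropan-1-one | C[C@H](O)C(=O)c1ccc(OCc2ccccc2)c(OC)c1 | intermediate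
28 | (S)-1-(4-benzyloxy-3-methoxyphenyl)-1-oxopropan-2-yl 4-methylbenzenesulfonate | C[C@H](OS(=O)(=O)c1ccc(C)cc1)C(=O)c1ccc(OCc2ccccc2)c(OC)c1 | intermediate
29 | (2R)-1-(4-benzyloxy-3-methoxyphenyl)-2-{4-[(2R,3R,4R,5S)-5-(3-methoxy-4-tosyloxyphenyl)-3,4-dimethyloxolan-2-yl]-2-methoxyphenoxy}propan-1-one | COc1cc(C(=O)[C@@H](C)Oc2ccc([C@@H]3O[C@H](c4ccc(OS(=O)(=O)c5ccc(C)cc5)c(OC)c4)[C@H](C)[C@H]3C)cc2OC)ccc1OCc1ccccc1 | intermediate
30 | (1R,2R)-1-(4-benzyloxy-3-methoxyphenyl)-2-{4-[(2R,3R,4R,5S)-5-(3-methoxy-4-tosyloxyphenyl)-3,4-dimethyloxolan-2-yl]-2-methoxyphenoxy}propan-1-ol | COc1cc([C@@H](O)[C@@H](C)Oc2ccc([C@@H]3O[C@H](c4ccc(OS(=O)(=O)c5ccc(C)cc5)c(OC)c4)[C@H](C)[C@H]3C)cc2OC)ccc1OCc1ccccc1 | intermediate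
31 | (1R,2R)-1-(4-benzyloxy-3-methoxyphenyl)-2-{4-[(2R,3R,4R,5S)-5-(4-hydroxy-3-methoxyphenyl)-3,4-dimethyloxolan-2-yl]-2-methoxyphenoxy}propan-1-ol | COc1cc([C@@H](O)[C@@H](C)Oc2ccc([C@@H]3O[C@H](c4ccc(O)c(OC)c4)[C@H](C)[C@H]3C)cc2OC)ccc1OCc1ccccc1 | intermediate
32 | (1R,2R)-1-(4-hydroxy-3-methoxyphenyl)-2-{4-[(2R,3R,4R,5S)-5-(4-hydroxy-3-methoxyphenyl)-3,4-dimethyloxolan-2-yl]-2-methoxyphenoxy}propan-1-ol | COc1cc([C@@H](O)[C@@H](C)Oc2ccc([C@@H]3O[C@H](c4ccc(O)c(OC)c4)[C@H](C)[C@H]3C)cc2OC)ccc1O | target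

Total step count: 17. Longest linear sequence: 13 steps (steps 1–5, 7–10, 14–17, from vanillin).

Steps most likely to fail

1. Step 9 (ring closure). The C2 cation may lose the C3 proton and be reprotonated, which would erode the C3 configuration; equilibration toward the 2,3-trans ring may stall; or the cation may be diverted into Friedel–Crafts ring closure.

2. Step 15 (ketone reduction). Hydride delivery may show poor facial selectivity if a lithium chelate between the carbonyl and the C8 ether oxygen competes with the Felkin–Anh pathway, which would give the erythro epimer. The fallback accepts the chelate product and inverts C7. It sets out from ketone 29. Zn(BH4)2 (Et2O, 0 °C), a chelation-controlled reduction, should give the erythro (7S,8R) alcohol F1. Mitsunobu esterification with 4-nitrobenzoic acid (PPh3, DIAD, THF, 0 °C) should invert C7 and give the (7R,8R) 4-nitrobenzoate F2. The conditions of step 16 (KOH, MeOH/THF) should then cleave the ester and the tosylate together. The fallback comes back to the route at 31.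

3. Step 14 (phenol alkylation). Base-induced enolisation of tosylate 28 or of product 29 may erode the C8 configuration, and elimination may compete with substitution. The fallback builds the ketone after the ether bond. It sets out from phenol 23. A Mitsunobu reaction with ethyl (S)-lactate 24 (PPh3, DIAD, THF), which inverts the lactate centre, should give the ethyl (R)-2-aryloxypropanoate F3. MeNHOMe·HCl with i-PrMgCl (THF, −20 °C) should give the Weinreb amide F4. Addition of Grignard reagent 26 (THF, 0 °C) should give the ketone. The fallback comes back to the route at 29.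

Further compounds

F1 | step 15 | (1S,2R)-1-(4-benzyloxy-3-methoxyphenyl)-2-{4-[(2R,3R,4R,5S)-5-(3-methoxy-4-tosyloxyphenyl)-3,4-dimethyloxolan-2-yl]-2-methoxyphenoxy}propan-1-ol (erythro) | COc1cc([C@H](O)[C@@H](C)Oc2ccc([C@@H]3O[C@H](c4ccc(OS(=O)(=O)c5ccc(C)cc5)c(OC)c4)[C@H](C)[C@H]3C)cc2OC)ccc1OCc1ccccc1
F2 | step 15 | (1R,2R)-1-(4-benzyloxy-3-methoxyphenyl)-2-{4-[(2R,3R,4R,5S)-5-(3-methoxy-4-tosyloxyphenyl)-3,4-dimethyloxolan-2-yl]-2-methoxyphenoxy}propyl 4-nitrobenzoate | COc1cc([C@@H](OC(=O)c2ccc(cc2)[N+](=O)[O-])[C@@H](C)Oc2ccc([C@@H]3O[C@H](c4ccc(OS(=O)(=O)c5ccc(C)cc5)c(OC)c4)[C@H](C)[C@H]3C)cc2OC)ccc1OCc1ccccc1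
F3 | step 14 | ethyl (2R)-2-{4-[(2R,3R,4R,5S)-5-(3-methoxy-4-tosyloxyphenyl)-3,4-dimethyloxolan-2-yl]-2-methoxyphenoxy}propanoate | CCOC(=O)[C@@H](C)Oc1ccc([C@@H]2O[C@H](c3ccc(OS(=O)(=O)c4ccc(C)cc4)c(OC)c3)[C@H](C)[C@H]2C)cc1OC
F4 | step 14 | (2R)-N-methoxy-N-methyl-2-{4-[(2R,3R,4R,5S)-5-(3-methoxy-4-tosyloxyphenyl)-3,4-dimethyloxolan-2-yl]-2-methoxyphenoxy}propanamide | CON(C)C(=O)[C@@H](C)Oc1ccc([C@@H]2O[C@H](c3ccc(OS(=O)(=O)c4ccc(C)cc4)c(OC)c3)[C@H](C)[C@H]2C)cc1OC
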